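This flask is fed slowly: the pre-initiator loses half of itself in 5.78 min, longer than the 0.11 min in which impurity as charged halves initiator, and we follow what the chains do with that trickle.

free monomer 0.20 M; transfer agent 2.00 mM; pre-initiator 5.0 mM; impurity 6.1 mM; time 1.0 h

    free monomer + initiator → living end + monomer in chains (k1 = 1.2 /M/min)
    free monomer + living end → monomer in chains + living end, rate k2*[living end]*[free monomer] (k2 = 220 /M/min)
    living end + transfer agent → dead chain (k3 = 170 /M/min)
    initiator + impurity → spent initiator (k4 = 990 /M/min)
    pre-initiator → initiator (k5 = 0.12 /min)

* average number of monomer units in a chain (chains begun, living or dead) at 1.0 h
* part of the free monomer that has reacted at 1.0 h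

- the average divides the monomer in chains by the number of chains begun, living and dead together
- run time (flask): 1.0 h

Growth and ending compete for each living end. Growth rate over ending rate, as charged, gives 129: the chain length, the units a living end takes before transfer agent ends it (the kinetic chain length). A living end's half-life of 2.0 min is far shorter than the run of 1.0 h, so by hand we take dp as the chain length at the mean fractions of free monomer and transfer agent.

Now the settings. With transfer agent held, chain length as charged goes in proportion to free monomer, so a neighbour flask with 0.12 M starts at 77.6. With free monomer held, it goes inversely with transfer agent. Impurity stands outside the ratio, but it bears on how many chains begin, because initiator's half-life against impurity as charged, 0.11 min, is shorter than its 2.9 min against free monomer as charged.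

With impurity at an assumed mean fraction of 0.590 and free monomer as charged, we estimate that 6.31% of the pre-initiator begins chains. By this estimate, those chains use a fraction 0.158 of the transfer agent and 0.204 of the free monomer. The fraction of free monomer left over the fraction of transfer agent left then ends near 0.945, so we expect the mean to cost little. Our reckoning gives dp 126 and c 19.9%.

The forecast gives 126 and 20.5%, holding that "monomer loss tracks transfer-agent loss through the ratio". Its c stands above ours.

The simulation gives 127 and 20.5%. Here is the chain length at the mean of start and end fractions, the end fractions being those of each run:

| Flask | Chain length at the mean | dp in the run |
|---|---|---|
| as charged | 126 | 127 |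
| free monomer 0.12 M | 76.4 | 77.2 |
| impurity 0.0024 M | 125 | 92.0 |

In the flask with impurity at 0.0024 M the mean stands above the run, with 2.5% of free monomer left.

In the flask as charged, the impurity's step had 51% of its turnover up to 1.0 h behind it by 0.100 h, when pre-initiator stood at 48.7% and 4.42% of the free monomer had reacted. Growth continued while living ends stood: 18.8% had reacted by 0.500 h, and at 10.0 h, with living end at 0 M, the reading was 20.5%.

The constants were chosen freely; the run is a simulation.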